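(Its constants are assumed; no experiment stands behind them.)

The target is made by reagent meeting catalyst intermediate A, so the rate asked about needs two fractions: the reagent left and the catalyst held in that intermediate.

    reagent + catalyst intermediate B → free catalyst + second product (k1 = 200 /M/h)
    second substrate + free catalyst ⇌ catalyst intermediate B (K2 = 1.9 /M, k2 = 130 /M/h)
    starting material + free catalyst ⇌ catalyst intermediate A (K3 = 69 /M, k3 = 330 /M/h)
    2 starting material → homo dimer (k4 = 0.45 /M/h)
    reagent + catalyst intermediate A → free catalyst + target (k5 = 440 /M/h)
    starting material + reagent → uncatalysed product (k6 = 1.6 /M/h)

starting material 0.25 M; second substrate 0.250 M; reagent 0.150 M; free catalyst 1.4 mM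

* apparent order in free catalyst when 50% of the starting material are converted (percent change of the rate of making target for one percent more free catalyst charged)

- percentages count the starting material that a species holds: one homo dimer counts as two
- where a step has two of a species, its rate is k times that concentration squared, and two are used at each turn
- charge of starting material (flask): 0.25 M

The catalyst charge is hardly any of the reagent charge, so I let its forms balance quickly. At its charge, reagent drains catalyst intermediate A at 66.0 /h, faster than it reverts at 4.78 /h. With each drain counted, I reckon 1.17 of catalyst intermediate A and 0.330 of catalyst intermediate B per free catalyst, so catalyst intermediate A holds 46.7% of the catalyst.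

At the start, that split gives 0.0432 M/h to target and 0.00556 M/h to second product. The uncatalysed step runs at 0.0600 M/h, and the homo dimer takes 0.0563 M/h of starting material.

Reagent is the limiting reagent, and I freeze its price at its starting value of 1.14: the fraction of its charge spent per fraction of the starting-material charge spent. At half conversion, this gives 43.2% of the reagent left.

A small relative step up in catalyst raises the price by 0.202 of that step, so the reagent left falls by 0.233 of it. By my reckoning catalyst intermediate A holds 47.0% of the catalyst at that point, and the split among all three forms shifts with the reagent left, so the rate follows reagent to the power 0.570. At fixed fractions the rate is first order in catalyst, so my order is one minus the product of these two, 0.867.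

The forecast gives 0.87, with a range of 0.78 to 0.97, on the ground that “extra catalyst leaves less reagent at that point”.

The simulation gives 0.86. That conversion is reached at 1.46 h, with target being made at 0.0183 M/h. At 3.00 h the flask holds 32.1% of its starting material, so the frozen price gives 22.9% of the reagent left, and the flask holds 18.9%.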